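**Strategy.** Ring A of the furofuran (O–C7–C8–C8'–C9'; C7 and C7' carry the aryl groups, C8' the acetate, C9 and C9' are the OCH2 carbons) is disconnected at O–C9' and at the ring-fusion bond C8–C8'. The route exploits the O–C7–C8 triad of ring A, stored as a strained aryl vinyl oxirane: zerovalent palladium opens the allylic C8–O bond, the freed C7 alkoxide adds to the CH2 terminus (C9') of an aryl vinyl ketone, and the enolate carbon (C8') closes onto allyl carbon C8. One operation thus builds ring A from an epoxide and an enone; the vinyl group later becomes C9, the ketone C7' of ring B.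

Key step: step 5

Remark on the chemistry: the L-fructose-derived Shi ketone (a catalyst) and the Davis oxaziridine are taken as purchasable. The acetate is installed in step 6 and carried through, because a bridgehead tertiary alcohol is awkward to acetylate late.

Step 1
Reactants: 1 4-(benzyloxy)-3-methoxybenzaldehyde
Product: 2 1-(benzyloxy)-4-[(1E)-buta-1,3-dien-1-yl]-2-methoxybenzene
Conditions: diethyl allylphosphonate, n-BuLi, THF–HMPA, −78 °C → rt
Reagents that add atoms: diethyl allylphosphonate, C=CCP(=O)(OCC)OCC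
Why: Horner–Wadsworth–Emmons olefination through the α-carbon of the lithiated allylphosphonate should give the terminal diene, the new C7=C8 alkene being set E by the reversible addition and anti-periplanar phosphate elimination that HMPA promotes.

Step 2
Reactants: 2 1-(benzyloxy)-4-[(1E)-buta-1,3-dien-1-yl]-2-methoxybenzene
Product: 3 (2S,3S)-2-[4-(benzyloxy)-3-methoxyphenyl]-3-ethenyloxirane (trans)
Conditions: L-fructose-derived Shi ketone (30 mol%), KHSO5 (as Oxone), K2CO3, Bu4NHSO4, MeCN–(MeO)2CH2–aq. Na2B4O7 buffer (pH 10.5), 0 °C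
Reagents that add atoms: potassium peroxymonosulfate, [K+].[O-]S(=O)(=O)OO
Why: Shi asymmetric epoxidation, in which the chiral dioxirane should attack the electron-rich trans-disubstituted styrenyl alkene rather than the terminal vinyl group through the spiro transition state, the L-configured ketone setting both oxirane carbons S and the basic buffer protecting the acid-labile benzylic epoxide.

Step 3
Reactants: 1 4-(benzyloxy)-3-methoxybenzaldehyde
Product: 4 1-[4-(benzyloxy)-3-methoxyphenyl]prop-2-en-1-ol (racemic)
Conditions: CH2=CHMgBr, THF, −78 → 0 °C; H2O work-up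
Reagents that add atoms: vinylmagnesium bromide, C=C[Mg]Br
Why: Grignard 1,2-addition to the aldehyde should be clean, and the new carbinol centre needs no control because it is oxidised in the next step.

Step 4
Reactants: 4 1-[4-(benzyloxy)-3-methoxyphenyl]prop-2-en-1-ol
Product: 5 1-[4-(benzyloxy)-3-methoxyphenyl]prop-2-en-1-one
Conditions: MnO2 (activated, excess), CH2Cl2, rt; used at once
Reagents that add atoms: none
Why: MnO2 oxidation is selective for an alcohol that is both allylic and benzylic and should deliver the polymerisation-prone aryl vinyl ketone under neutral conditions.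

Step 5
Reactants: 3 (2S,3S)-2-[4-(benzyloxy)-3-methoxyphenyl]-3-ethenyloxirane, 5 1-[4-(benzyloxy)-3-methoxyphenyl]prop-2-en-1-one
Product: 8 [4-(benzyloxy)-3-methoxyphenyl]{(3R,4R,5R)-5-[4-(benzyloxy)-3-methoxyphenyl]-4-ethenyloxolan-3-yl}methanone, via π-allylpalladium alkoxide zwitterion 6 (not isolated), via oxa-Michael palladium enolate 7 (not isolated)
Conditions: Pd2(dba)3·CHCl3 (2.5 mol%), Ph2PCH2CH2PPh2 (6 mol%), THF, 0 °C → rt; 5 added slowly
Reagents that add atoms: none
Why: Zerovalent palladium ionises the allylic C8–O bond of 3 with inversion (strain release; the benzylic C7–O bond stays intact) to give zwitterion 6, whose C7 alkoxide adds in an oxa-Michael fashion to the CH2 terminus of 5 (O–C9' bond); enolate 7 then attacks allyl carbon C8 anti to palladium (C8–C8' bond) and releases the catalyst. The closest known reaction type is the palladium-catalysed formal [3+2] cycloaddition of vinyl oxiranes with electron-poor alkenes, and a singly activated aryl vinyl ketone sits at the less activated end of that scope. Ring A closes by a 5-exo C-allylation, whereas attack at the CH2 allyl terminus or O-allylation of the enolate would need seven- or nine-membered rings. C7 is carried over unchanged from 3; C8 is set trans to the C7 aryl group by the double inversion from the trans-oxirane and, should the allyl complex equilibrate by π–σ–π isomerisation through its CH2 terminus, by the less hindered trans ring-closure transition state; C8' is an epimerisable ketone α-carbon that should settle trans to the vinyl group and is reset in step 6. The step needs ionisation at C8 rather than C7, which the vinyl group secures, and 1,4- rather than 1,2-addition of the alkoxide, which the conjugated aryl ketone secures. Slow addition of 5 should keep enolate–enone oligomerisation down.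

Step 6
Reactants: 8 [4-(benzyloxy)-3-methoxyphenyl]{(3R,4R,5R)-5-[4-(benzyloxy)-3-methoxyphenyl]-4-ethenyloxolan-3-yl}methanone
Product: 10 (3R,4S,5R)-3-[4-(benzyloxy)-3-methoxybenzoyl]-5-[4-(benzyloxy)-3-methoxyphenyl]-4-ethenyloxolan-3-yl acetate, via potassium alkoxide of the α-hydroxy ketone 9 (not isolated)
Conditions: KN(SiMe3)2, THF, −78 °C; 2-(phenylsulfonyl)-3-phenyloxaziridine, −78 °C; then Ac2O, DMAP (cat.), −78 → 0 °C
Reagents that add atoms: 2-(phenylsulfonyl)-3-phenyloxaziridine, O=S(=O)(c1ccccc1)N1OC1c1ccccc1; acetic anhydride, CC(=O)OC(C)=O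
Why: Davis enolate hydroxylation with in situ O-acetylation, in which the oxaziridine should attack the exocyclic potassium enolate on the ring face anti to the adjacent C8 vinyl group, so that C8' is set with oxygen trans to vinyl (cis to the C7 aryl group) whatever its configuration in 8, and the tertiary alkoxide is trapped as the acetate.

Step 7
Reactants: 10 (3R,4S,5R)-3-[4-(benzyloxy)-3-methoxybenzoyl]-5-[4-(benzyloxy)-3-methoxyphenyl]-4-ethenyloxolan-3-yl acetate
Product: 12 (3R,4S,5R)-5-[4-(benzyloxy)-3-methoxyphenyl]-3-{(S)-[4-(benzyloxy)-3-methoxyphenyl](hydroxy)methyl}-4-(hydroxymethyl)oxolan-3-yl acetate, via secondary ozonide 11 (not isolated)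
Conditions: O3, CH2Cl2, −78 °C (Sudan Red end point); then MeOH, NaBH4, −78 → 0 °C; AcOH quench
Reagents that add atoms: ozone, [O-][O+]=O
Why: Ozonolysis with reductive borohydride work-up excises the terminal vinyl carbon and gives the C9 primary alcohol without a free β-acetoxy aldehyde, while hydride should add to the aryl ketone in the Felkin–Anh sense (acetoxy group anti to the incoming hydride, C8 as the medium and C9' as the small substituent), which sets C7' as S.

Step 8
Reactants: 12 (3R,4S,5R)-5-[4-(benzyloxy)-3-methoxyphenyl]-3-{(S)-[4-(benzyloxy)-3-methoxyphenyl](hydroxy)methyl}-4-(hydroxymethyl)oxolan-3-yl acetate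
Product: 13 dibenzyl ether of the target
Conditions: PPh3, DIAD, THF, 0 °C → rt
Reagents that add atoms: none
Why: Mitsunobu cyclodehydration of a 1,4-diol, in which the unhindered primary C9 hydroxyl is activated as the oxyphosphonium ion and displaced 5-exo-tet by the C7' hydroxyl, so ring B should close under neutral conditions with retention at C7' and with the cis ring fusion dictated by the cis arrangement of C9 and C7' on ring A.

Step 9
Reactants: 13 dibenzyl ether of the target
Product: 14 target
Conditions: H2 (1 atm), palladium on carbon (Pd/C, 10 %), EtOAc, rt; stopped at full debenzylation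
Reagents that add atoms: none
Why: Hydrogenolysis under neutral conditions should cleave the two aryl benzyl ethers faster than the benzylic C–O bonds of the furofuran rings and leaves the tertiary acetate untouched.

**Compound list**

1 | 4-(benzyloxy)-3-methoxybenzaldehyde | COc1cc(C=O)ccc1OCc1ccccc1 | starting material
2 | 1-(benzyloxy)-4-[(1E)-buta-1,3-dien-1-yl]-2-methoxybenzene | C=C/C=C/c1ccc(OCc2ccccc2)c(OC)c1 | intermediate
3 | (2S,3S)-2-[4-(benzyloxy)-3-methoxyphenyl]-3-ethenyloxirane | C=C[C@@H]1O[C@H]1c1ccc(OCc2ccccc2)c(OC)c1 | intermediate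
4 | 1-[4-(benzyloxy)-3-methoxyphenyl]prop-2-en-1-ol (racemic) | C=CC(O)c1ccc(OCc2ccccc2)c(OC)c1 | intermediate
5 | 1-[4-(benzyloxy)-3-methoxyphenyl]prop-2-en-1-one | C=CC(=O)c1ccc(OCc2ccccc2)c(OC)c1 | intermediate
6 | π-allylpalladium alkoxide zwitterion from 3 (drawn as the η1-allyl form, phosphine ligand omitted) | [O-][C@H](/C=C/C[Pd+])c1ccc(OCc2ccccc2)c(OC)c1 | intermediate
7 | oxa-Michael palladium enolate from 6 and 5 (same drawing convention) | [O-]C(=CCO[C@H](/C=C/C[Pd+])c1ccc(OCc2ccccc2)c(OC)c1)c1ccc(OCc2ccccc2)c(OC)c1 | intermediate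
8 | [4-(benzyloxy)-3-methoxyphenyl]{(3R,4R,5R)-5-[4-(benzyloxy)-3-methoxyphenyl]-4-ethenyloxolan-3-yl}methanone (aryl/vinyl trans, vinyl/aroyl trans) | COc1cc([C@@H]2OC[C@H](C(=O)c3ccc(OCc4ccccc4)c(OC)c3)[C@H]2C=C)ccc1OCc1ccccc1 | intermediate
9 | potassium alkoxide of [4-(benzyloxy)-3-methoxyphenyl]{(3R,4S,5R)-5-[4-(benzyloxy)-3-methoxyphenyl]-4-ethenyl-3-hydroxyoxolan-3-yl}methanone | COc1cc([C@@H]2OC[C@@]([O-])(C(=O)c3ccc(OCc4ccccc4)c(OC)c3)[C@H]2C=C)ccc1OCc1ccccc1.[K+] | intermediate
10 | (3R,4S,5R)-3-[4-(benzyloxy)-3-methoxybenzoyl]-5-[4-(benzyloxy)-3-methoxyphenyl]-4-ethenyloxolan-3-yl acetate | COc1cc([C@@H]2OC[C@@](OC(C)=O)(C(=O)c3ccc(OCc4ccccc4)c(OC)c3)[C@H]2C=C)ccc1OCc1ccccc1 | intermediate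
11 | secondary ozonide of 10 (1,2,4-trioxolan-3-yl group in place of the vinyl group, epimer mixture at the trioxolane carbon) | COc1cc([C@@H]2OC[C@@](OC(C)=O)(C(=O)c3ccc(OCc4ccccc4)c(OC)c3)[C@H]2C5OCOO5)ccc1OCc1ccccc1 | intermediate
12 | (3R,4S,5R)-5-[4-(benzyloxy)-3-methoxyphenyl]-3-{(S)-[4-(benzyloxy)-3-methoxyphenyl](hydroxy)methyl}-4-(hydroxymethyl)oxolan-3-yl acetate | COc1cc([C@@H]2OC[C@@](OC(C)=O)([C@@H](O)c3ccc(OCc4ccccc4)c(OC)c3)[C@H]2CO)ccc1OCc1ccccc1 | intermediate
13 | dibenzyl ether of the target (both phenols as benzyl ethers, stereochemistry as in 14) | COc1cc([C@@H]2OC[C@@]3(OC(C)=O)[C@H](c4ccc(OCc5ccccc5)c(OC)c4)OC[C@@H]23)ccc1OCc1ccccc1 | intermediate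
14 | target (cis-fused 3,7-dioxabicyclo[3.3.0]octane, both aryl groups exo, acetate on the bridgehead next to C7'; C7 R, C8 S, C7' S, C8' R) | COc1cc([C@@H]2OC[C@@]3(OC(C)=O)[C@H](c4ccc(O)c(OC)c4)OC[C@@H]23)ccc1O | target

**Step count.** Total: 9 steps. Longest linear sequence: 7 steps (steps 1, 2, 5, 6, 7, 8, 9; the branch through steps 3 and 4 is equally long).

**Steps most likely to fail**

Step 5. The oxa-Michael addition to a singly activated enone may be too reversible for ring closure to compete. In that case 5 could oligomerise under alkoxide or phosphine catalysis, 3 could isomerise on palladium to a dienol or enone, and the 7,8-trans selectivity could erode. The fallback sets out from 3 and switches to a doubly activated acceptor, building the aryl ketone afterwards. Annulation of 3 with dimethyl 2-methylenemalonate (Pd(PPh3)4, THF) should give dimethyl (4R,5R)-5-[4-(benzyloxy)-3-methoxyphenyl]-4-ethenyloxolane-3,3-dicarboxylate F1. Krapcho demethoxycarbonylation (LiCl, wet DMSO, 140 °C) should then give methyl (3R,4R,5R)-5-[4-(benzyloxy)-3-methoxyphenyl]-4-ethenyloxolane-3-carboxylate F2. Amidation (MeONHMe·HCl, i-PrMgCl, THF, −20 °C) gives the Weinreb amide (3R,4R,5R)-5-[4-(benzyloxy)-3-methoxyphenyl]-4-ethenyl-N-methoxy-N-methyloxolane-3-carboxamide F3. Addition of the aryllithium made from 4-bromo-1-(benzyloxy)-2-methoxybenzene and n-BuLi comes back to the route at 8.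

Step 7. The acetyl group may migrate from the tertiary oxygen to the newly formed alkoxides, hydride may be delivered to the wrong face of the ketone, and ozone may attack the electron-rich arenes. The fallback sets out from 10 and makes both the position of the acetyl group and the C7' configuration irrelevant. After the same ozonolysis and borohydride reduction the crude product is deliberately deacetylated (K2CO3, MeOH) to (3R,4S,5R)-5-[4-(benzyloxy)-3-methoxyphenyl]-3-{[4-(benzyloxy)-3-methoxyphenyl](hydroxy)methyl}-4-(hydroxymethyl)oxolan-3-ol F4, either C7' epimer being acceptable. Ring B is then closed through the C7' benzylic cation (camphorsulfonic acid cat., CH2Cl2, 0 °C), which should give the exo-aryl bridgehead alcohol F5 from both epimers. Acetylation of the tertiary alcohol (Ac2O, DMAP, Et3N, 40 °C) comes back to the route at 13, bypassing 12 and step 8.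

Step 2. The electron-rich benzylic vinyl oxirane may be opened hydrolytically in the aqueous buffer, and some epoxidation may occur at the terminal alkene. The fallback sets out from 1 and builds the oxirane under anhydrous conditions before the vinyl group exists. Horner–Wadsworth–Emmons olefination (triethyl phosphonoacetate, NaH, THF) gives ethyl (2E)-3-[4-(benzyloxy)-3-methoxyphenyl]prop-2-enoate F6. Reduction with i-Bu2AlH (CH2Cl2, −78 °C) gives (2E)-3-[4-(benzyloxy)-3-methoxyphenyl]prop-2-en-1-ol F7. Sharpless asymmetric epoxidation (Ti(Oi-Pr)4, L-(+)-diethyl tartrate, t-BuOOH, 4 Å sieves, CH2Cl2, −20 °C) gives {(2S,3S)-3-[4-(benzyloxy)-3-methoxyphenyl]oxiran-2-yl}methanol F8. Parikh–Doering oxidation (SO3·pyridine, DMSO, Et3N) gives (2R,3S)-3-[4-(benzyloxy)-3-methoxyphenyl]oxirane-2-carbaldehyde F9. Wittig methylenation (Ph3P=CH2, THF, −78 °C) comes back to the route at 3.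

Further compounds
F1 | step 5 | dimethyl (4R,5R)-5-[4-(benzyloxy)-3-methoxyphenyl]-4-ethenyloxolane-3,3-dicarboxylate | COc1cc([C@@H]2OCC(C(=O)OC)(C(=O)OC)[C@H]2C=C)ccc1OCc1ccccc1
F2 | step 5 | methyl (3R,4R,5R)-5-[4-(benzyloxy)-3-methoxyphenyl]-4-ethenyloxolane-3-carboxylate | COc1cc([C@@H]2OC[C@H](C(=O)OC)[C@H]2C=C)ccc1OCc1ccccc1
F3 | step 5 | (3R,4R,5R)-5-[4-(benzyloxy)-3-methoxyphenyl]-4-ethenyl-N-methoxy-N-methyloxolane-3-carboxamide | COc1cc([C@@H]2OC[C@H](C(=O)N(C)OC)[C@H]2C=C)ccc1OCc1ccccc1
F4 | step 7 | (3R,4S,5R)-5-[4-(benzyloxy)-3-methoxyphenyl]-3-{[4-(benzyloxy)-3-methoxyphenyl](hydroxy)methyl}-4-(hydroxymethyl)oxolan-3-ol (either C7' epimer) | COc1cc([C@@H]2OC[C@@](O)(C(O)c3ccc(OCc4ccccc4)c(OC)c3)[C@H]2CO)ccc1OCc1ccccc1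
F5 | step 7 | dibenzyl ether of the deacetylated target | COc1cc([C@@H]2OC[C@@]3(O)[C@H](c4ccc(OCc5ccccc5)c(OC)c4)OC[C@@H]23)ccc1OCc1ccccc1
F6 | step 2 | ethyl (2E)-3-[4-(benzyloxy)-3-methoxyphenyl]prop-2-enoate | CCOC(=O)/C=C/c1ccc(OCc2ccccc2)c(OC)c1
F7 | step 2 | (2E)-3-[4-(benzyloxy)-3-methoxyphenyl]prop-2-en-1-ol | OC/C=C/c1ccc(OCc2ccccc2)c(OC)c1
F8 | step 2 | {(2S,3S)-3-[4-(benzyloxy)-3-methoxyphenyl]oxiran-2-yl}methanol | OC[C@@H]1O[C@H]1c1ccc(OCc2ccccc2)c(OC)c1
F9 | step 2 | (2R,3S)-3-[4-(benzyloxy)-3-methoxyphenyl]oxirane-2-carbaldehyde | O=C[C@@H]1O[C@H]1c1ccc(OCc2ccccc2)c(OC)c1
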